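The runs were generated by integration on assumed constants, and the scatter is random.

Read the flask at 2.5 h through f, the fraction of substrate left, not through what has been made.

all flasks: substrate 0.50 M
- cedar: coupling partner 1.1 equiv; the very flask that is asked about, followed so far
- flask: coupling partner 1.10 equiv; time 2.5 h

- cedar (time / min: substrate / %, first product / %): 8.00: 92.8, 6.4; 15.0: 86.8, 10.7; 25.0: 80.7, 13.9; 30.0: 78.4, 16.2

(standard deviation of a reading: 0.5 percentage points)



* how much substrate there is at 2.5 h, in percent of the substrate charged
* how much first product there is at 2.5 h, in percent of the substrate charged
* how much bis adduct there is at 2.5 h, in percent of the substrate charged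
* how much triple product there is at 2.5 h, in percent of the substrate charged

Take substrate loss as first order in substrate and in coupling partner, so that −ln f grows with the partner the flask has held over time. The last cedar reading, at 30.0 min, gives 0.885 /M/h for κ, which is −ln f divided by the time and by the partner concentration charged. With partner taken as held at its charge, κ multiplied by that charge acts as a pseudo-first-order rate constant for substrate. My own reckoning holds partner at its charge and gives f = 29.6% at 2.5 h. Partner is used as substrate goes, so I commit to more substrate than that, without a firm figure.

The forecast gives 49% substrate, 21% first product, 23% bis adduct and 7% triple product, and adds: “The split among the later products is the least certain part”.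

The flask gives 46.2% substrate, 13.0% first product, 13.3% bis adduct and 4.82% triple product.

    substrate + coupling partner → first product + released group (k = 3.00 × 10⁻⁴ /M/s)
    coupling partner + first product → bis adduct + released group (k = 6.10 × 10⁻⁴ /M/s)
    coupling partner + bis adduct → triple product + released group (k = 4.90 × 10⁻⁴ /M/s)
    first product → side product (k = 1.40 × 10⁻⁴ /s)
    substrate → decomposition product (k = 2.60 × 10⁻⁷ /s)
    triple product ⇌ isomer of the product (K = 1.50, k = 2.70 × 10⁻⁴ /s)

Recompute κ for this flask over the whole run: it is 0.561 /M/h, less than the early reading, with coupling partner at 23% of its charge at 2.5 h. Carry this κ to the neighbour flask charged with 0.660 equiv of coupling partner, substrate and time unchanged. It gives f = 62.9%. That neighbour flask holds 62.5% substrate, and its coupling partner stands at 24% of its own charge.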